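**Assumption:** an R-selective flavin-dependent monooxygenase of the TropB/AzaH type (wild type or a screened homologue) accepts ketone 8; dienones are drawn as their hydrogen-bonded enol tautomers.

## Retrosynthetic overview

1. Gilluone B ⇐ C→O acyl shift (retro-Claisen) in ring A of C-acyl precursor 14 ⇐ C-methylation that creates the quaternary carbon of ring A in 13.
2. Methylene-bridged bis(dienone) 13 ⇐ Mannich base 11 of the aminated o-quinol (ring B) + o-quinol 9 (ring A).
3. Both rings ⇐ the same o-quinol 9 ⇐ enzymatic oxidative dearomatization of acylresorcinol 8 (sets the carbinol centre of each ring).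
4. 8 ⇐ Friedel–Crafts acylation of arene 7 (from 2,4,6-trihydroxybenzaldehyde) with (R)-2-methylbutanoyl chloride ⇐ asymmetric hydrogenation of tiglic acid.
5. No ring is built de novo: both six-membered rings are the benzene ring of 7; ring B is finished first (amination), ring A last (quaternisation, acyl shift).

## Route

**Step 1**
Reactants: 1 tiglic acid
Product: 2 (R)-2-methylbutanoic acid
Conditions: H2 (4 atm), Ru(OAc)2[(R)-H8-BINAP] (0.5 mol %), MeOH, 20 °C
Reagents that add atoms: none
Why: Noyori-type asymmetric hydrogenation in which the substrate binds ruthenium as its carboxylate and the (R)-biaryl diphosphine shields one alkene face, so H2 adds to give the (R)-acid (about 97% ee expected, sense checked by optical rotation).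

**Step 2**
Reactants: 2 (R)-2-methylbutanoic acid
Product: 3 (R)-2-methylbutanoyl chloride
Conditions: (COCl)2 (1.2 equiv), DMF (cat.), CH2Cl2, 0 °C → rt, used crude
Reagents that add atoms: oxalyl chloride, ClC(=O)C(=O)Cl
Why: acyl chloride formation through the Vilsmeier-type chloroiminium under base-free conditions, so no ketene forms and the α-stereocentre is untouched.

**Step 3**
Reactants: 4 2,4,6-trihydroxybenzaldehyde
Product: 5 2,6-dihydroxy-4-methoxybenzaldehyde
Conditions: MeI (1.05 equiv), K2CO3 (1.0 equiv), acetone, 0 °C → rt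
Reagents that add atoms: iodomethane, CI
Why: Williamson etherification that is selective because the 2- and 6-hydroxyls are tied up in hydrogen bonds to the aldehyde while the 4-hydroxyl (a vinylogous acid) is the one deprotonated by a single equivalent of carbonate.

**Step 4**
Reactants: 5 2,6-dihydroxy-4-methoxybenzaldehyde
Product: 7 5-methoxy-2-methylbenzene-1,3-diol, via benzylic alcohol 6 (not isolated)
Conditions: H2 (3 atm), 10% Pd/C, AcOH, HCl (cat.), rt
Reagents that add atoms: none
Why: hydrogenation of the aldehyde followed by hydrogenolysis of the electron-rich, doubly ortho-hydroxylated benzylic C–O bond gives the methyl group and a symmetric arene whose two free positions are equivalent.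

**Step 5**
Reactants: 7 5-methoxy-2-methylbenzene-1,3-diol; 3 (R)-2-methylbutanoyl chloride
Product: 8 (2R)-1-(2,4-dihydroxy-6-methoxy-3-methylphenyl)-2-methylbutan-1-one
Conditions: AlCl3 (2.5 equiv), CH2Cl2–PhNO2, 0 °C, 3 h, then cold aq. HCl
Reagents that add atoms: none
Why: Friedel–Crafts acylation at the only type of free ring position, placing the ketone between OH and OMe; the low temperature limits AlCl3-mediated ortho-demethylation and enolisation of the α-stereocentre (ee checked by chiral HPLC).

**Step 6**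
Reactants: 8 (2R)-1-(2,4-dihydroxy-6-methoxy-3-methylphenyl)-2-methylbutan-1-one
Product: 9 (6R)-5,6-dihydroxy-3-methoxy-6-methyl-4-[(2R)-2-methylbutanoyl]cyclohexa-2,4-dien-1-one
Conditions: R-selective FAD-dependent monooxygenase (TropB/AzaH type, clarified E. coli lysate), NADP+ (cat.), phosphite dehydrogenase, Na2HPO3, air, KH2PO4/K2HPO4 buffer pH 8.0 with 5% DMSO, 30 °C
Reagents that add atoms: dioxygen, O=O
Why: biocatalytic oxidative dearomatization in which the enzyme's C4a-hydroperoxyflavin hydroxylates the methyl-bearing carbon between the two phenols of the 2,4-dihydroxy-3-methylaryl ketone motif from one face only, setting the (6R) carbinol that later becomes the oxygenated quaternary centre of both rings.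

**Step 7**
Reactants: 9 (6R)-5,6-dihydroxy-3-methoxy-6-methyl-4-[(2R)-2-methylbutanoyl]cyclohexa-2,4-dien-1-one
Product: 10 (6R)-5-amino-6-hydroxy-3-methoxy-6-methyl-4-[(2R)-2-methylbutanoyl]cyclohexa-2,4-dien-1-one
Conditions: NH4OAc (5 equiv), MeOH, 25 °C, 16 h
Reagents that add atoms: ammonium acetate, CC(=O)[O-].[NH4+]
Why: enaminone formation by condensation of ammonia at the ring carbon of the enolised β-diketone, which is activated by the adjacent carbinol and gives the N–H···O=C chelated, fully conjugated vinylogous amide under reversible buffered conditions, whereas the cyclic β-methoxy enone needs much harsher conditions for aminolysis.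

**Step 8**
Reactants: 10 (6R)-5-amino-6-hydroxy-3-methoxy-6-methyl-4-[(2R)-2-methylbutanoyl]cyclohexa-2,4-dien-1-one
Product: 11 (6R)-5-amino-2-[(dimethylamino)methyl]-6-hydroxy-3-methoxy-6-methyl-4-[(2R)-2-methylbutanoyl]cyclohexa-2,4-dien-1-one
Conditions: Eschenmoser's salt (1.2 equiv), K2CO3 (1.2 equiv), MeCN, 0 °C → rt
Reagents that add atoms: Eschenmoser's salt (N,N-dimethylmethyleneiminium iodide), C=[N+](C)C.[I-]
Why: Mannich reaction at C2, the only unsubstituted nucleophilic carbon (β-carbon of the enol ether and δ-carbon of the dienamine), giving a gramine-like aminomethyl handle that carries the future bridge carbon.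

**Step 9**
Reactants: 11 Mannich base; 9 o-quinol (1.3 equiv)
Product: 13 (6R)-5-amino-2-{[(5R)-4,5-dihydroxy-2-methoxy-5-methyl-3-[(2R)-2-methylbutanoyl]-6-oxocyclohexa-1,3-dien-1-yl]methyl}-6-hydroxy-3-methoxy-6-methyl-4-[(2R)-2-methylbutanoyl]cyclohexa-2,4-dien-1-one, via iminomethide 12 (not isolated)
Conditions: MeCN, 45 °C, N2 stream, then pH 4 buffer
Reagents that add atoms: none
Why: elimination–Michael addition (gramine-type alkylation) in which the vinylogous acid 9 protonates the amine, dimethylamine leaves to give the exocyclic methylene acceptor 12, and the anion of 9 adds through its only free nucleophilic carbon (the other bears the acyl group); no stereocentre is formed and excess 9 suppresses double alkylation.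

**Step 10**
Reactants: 13 methylene-bridged bis(dienone)
Product: 14 (6R)-5-amino-6-hydroxy-2-{[(1R,5S)-5-hydroxy-2-methoxy-1,5-dimethyl-3-[(2R)-2-methylbutanoyl]-4,6-dioxocyclohex-2-en-1-yl]methyl}-3-methoxy-6-methyl-4-[(2R)-2-methylbutanoyl]cyclohexa-2,4-dien-1-one
Conditions: KOt-Bu (1.0 equiv), MeI (3 equiv), t-BuOH–THF, 0 °C → rt
Reagents that add atoms: iodomethane, CI
Why: C-alkylation of a vinylogous acid anion, in which one equivalent of base deprotonates only ring A (ring B is a non-acidic vinylogous amide), the acyl group blocks the second nucleophilic carbon, protic medium and soft MeI favour carbon over oxygen, and MeI should enter on the face carrying the neighbouring carbinol OH and not its methyl group (the face o-quinols normally react on), giving the (1′R) quaternary centre with the new methyl cis to that OH.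

**Step 11**
Reactants: 14 C-acyl precursor
Product: 16 gilluone B, via dimethyl ketal 15 (not isolated)
Conditions: DBU (0.2 equiv), MeOH, 0 °C → rt
Reagents that add atoms: methanol, CO (adds to ring A to give 15 and one methanol leaves again, so the ring A methoxy group of 16 can stem from the solvent)
Why: retro-Claisen C→O acyl shift in which reversible conjugate addition of methanol to the doubly activated β-methoxy enone carbon makes the acyl-bearing carbon sp3, the adjacent tertiary alkoxide attacks the side-chain ketone through a five-membered ring, C–C cleavage gives the tertiary ester and an enolate that expels methoxide to restore the enol ether; it is driven by relief of the crowded non-enolisable tricarbonyl array and touches no stereocentre (the (R)-acyl group moves intact).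

## Compound list

1 | tiglic acid, (E)-2-methylbut-2-enoic acid | C/C=C(\C)C(=O)O | starting material
2 | (R)-2-methylbutanoic acid | CC[C@@H](C)C(=O)O | intermediate
3 | (R)-2-methylbutanoyl chloride | CC[C@@H](C)C(Cl)=O | intermediate
4 | 2,4,6-trihydroxybenzaldehyde | O=Cc1c(O)cc(O)cc1O | starting material
5 | 2,6-dihydroxy-4-methoxybenzaldehyde | COc1cc(O)c(C=O)c(O)c1 | intermediate
6 | 2-(hydroxymethyl)-5-methoxybenzene-1,3-diol (benzylic alcohol, not isolated) | COc1cc(O)c(CO)c(O)c1 | intermediate
7 | 5-methoxy-2-methylbenzene-1,3-diol | COc1cc(O)c(C)c(O)c1 | intermediate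
8 | (2R)-1-(2,4-dihydroxy-6-methoxy-3-methylphenyl)-2-methylbutan-1-one | CC[C@@H](C)C(=O)c1c(O)c(C)c(O)cc1OC | intermediate
9 | (6R)-5,6-dihydroxy-3-methoxy-6-methyl-4-[(2R)-2-methylbutanoyl]cyclohexa-2,4-dien-1-one | CC[C@@H](C)C(=O)C1=C(O)[C@@](C)(O)C(=O)C=C1OC | intermediate
10 | (6R)-5-amino-6-hydroxy-3-methoxy-6-methyl-4-[(2R)-2-methylbutanoyl]cyclohexa-2,4-dien-1-one | CC[C@@H](C)C(=O)C1=C(N)[C@@](C)(O)C(=O)C=C1OC | intermediate
11 | (6R)-5-amino-2-[(dimethylamino)methyl]-6-hydroxy-3-methoxy-6-methyl-4-[(2R)-2-methylbutanoyl]cyclohexa-2,4-dien-1-one | CC[C@@H](C)C(=O)C1=C(N)[C@@](C)(O)C(=O)C(CN(C)C)=C1OC | intermediate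
12 | (6R)-6-hydroxy-5-imino-3-methoxy-6-methyl-2-methylidene-4-[(2R)-2-methylbutanoyl]cyclohex-3-en-1-one (iminomethide, not isolated) | C=C1C(=O)[C@](C)(O)C(=N)C(C(=O)[C@H](C)CC)=C1OC | intermediate
13 | (6R)-5-amino-2-{[(5R)-4,5-dihydroxy-2-methoxy-5-methyl-3-[(2R)-2-methylbutanoyl]-6-oxocyclohexa-1,3-dien-1-yl]methyl}-6-hydroxy-3-methoxy-6-methyl-4-[(2R)-2-methylbutanoyl]cyclohexa-2,4-dien-1-one | CC[C@@H](C)C(=O)C1=C(O)[C@@](C)(O)C(=O)C(CC2=C(OC)C(C(=O)[C@H](C)CC)=C(N)[C@@](C)(O)C2=O)=C1OC | intermediate
14 | (6R)-5-amino-6-hydroxy-2-{[(1R,5S)-5-hydroxy-2-methoxy-1,5-dimethyl-3-[(2R)-2-methylbutanoyl]-4,6-dioxocyclohex-2-en-1-yl]methyl}-3-methoxy-6-methyl-4-[(2R)-2-methylbutanoyl]cyclohexa-2,4-dien-1-one | O[C@]1(C)C(=O)C(C(=O)[C@H](C)CC)=C(OC)[C@@](C)(CC2=C(OC)C(C(=O)[C@H](C)CC)=C(N)[C@@](C)(O)C2=O)C1=O | intermediate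
15 | methanol adduct of 14: ring A dimethyl ketal, both epimers at the acyl-bearing ring carbon (not isolated) | O[C@]1(C)C(=O)C(C(=O)[C@H](C)CC)C(OC)(OC)[C@@](C)(CC2=C(OC)C(C(=O)[C@H](C)CC)=C(N)[C@@](C)(O)C2=O)C1=O | intermediate
16 | gilluone B, (1R,3R)-3-({(5R)-4-amino-5-hydroxy-2-methoxy-5-methyl-3-[(2R)-2-methylbutanoyl]-6-oxocyclohexa-1,3-dien-1-yl}methyl)-4-methoxy-1,3-dimethyl-2,6-dioxocyclohex-4-en-1-yl (2R)-2-methylbutanoate | CC[C@@H](C)C(=O)O[C@]1(C)C(=O)C=C(OC)[C@@](C)(CC2=C(OC)C(C(=O)[C@H](C)CC)=C(N)[C@@](C)(O)C2=O)C1=O | target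

## Step count and risks

Total step count: 11.
Longest linear sequence: 9 steps (4 → 5 → 7 → 8 → 9 → 10 → 11 → 13 → 14 → 16; the branch from 1 is equally long).

The three steps most likely to fail:

**Step 7 (site of amination).** Ammonia could condense at the side-chain carbonyl or displace the ring methoxy group. The fallback sets out from 9: TMSCHN2 (MeOH–toluene, 0 °C) O-methylates the acidic enol to the vinylogous ester (6R)-6-hydroxy-3,5-dimethoxy-6-methyl-4-[(2R)-2-methylbutanoyl]cyclohexa-2,4-dien-1-one F1. NH3 (7 M in MeOH, 0 °C) then replaces the 5-methoxy group by addition–elimination, because that carbon is β to the acyl carbonyl and the product is locked by an N–H···O=C hydrogen bond. The sequence returns to the route at 10.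

**Step 10 (quaternary carbon of ring A).** MeI could alkylate on oxygen or from the wrong face.

**Step 11 (acyl shift through the methanol adduct).** The shift may not start, or methanol may cleave the ketone intermolecularly. The fallback sets out from 14. LiOH (1 equiv), THF–H2O, 0 °C hydrolyses the acyl-activated enol ether of ring A to the β-triketone (6R)-5-amino-2-{[(1R,5S)-2,5-dihydroxy-1,5-dimethyl-3-[(2R)-2-methylbutanoyl]-4,6-dioxocyclohex-2-en-1-yl]methyl}-6-hydroxy-3-methoxy-6-methyl-4-[(2R)-2-methylbutanoyl]cyclohexa-2,4-dien-1-one F2. Its acyl-bearing carbon can now become an enolate, so Et3N in CH2Cl2 effects the ordinary retro-Claisen shift to the ring A enol (1R,3R)-3-({(5R)-4-amino-5-hydroxy-2-methoxy-5-methyl-3-[(2R)-2-methylbutanoyl]-6-oxocyclohexa-1,3-dien-1-yl}methyl)-4-hydroxy-1,3-dimethyl-2,6-dioxocyclohex-4-en-1-yl (2R)-2-methylbutanoate F3. TMSCHN2 then O-methylates the enol; the regioisomeric enol ether is removed by chromatography and the sequence returns to the route at 16.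

## Further compounds

F1 | step 7 | (6R)-6-hydroxy-3,5-dimethoxy-6-methyl-4-[(2R)-2-methylbutanoyl]cyclohexa-2,4-dien-1-one | CC[C@@H](C)C(=O)C1=C(OC)[C@@](C)(O)C(=O)C=C1OC
F2 | step 11 | (6R)-5-amino-2-{[(1R,5S)-2,5-dihydroxy-1,5-dimethyl-3-[(2R)-2-methylbutanoyl]-4,6-dioxocyclohex-2-en-1-yl]methyl}-6-hydroxy-3-methoxy-6-methyl-4-[(2R)-2-methylbutanoyl]cyclohexa-2,4-dien-1-one | O[C@]1(C)C(=O)C(C(=O)[C@H](C)CC)=C(O)[C@@](C)(CC2=C(OC)C(C(=O)[C@H](C)CC)=C(N)[C@@](C)(O)C2=O)C1=O
F3 | step 11 | (1R,3R)-3-({(5R)-4-amino-5-hydroxy-2-methoxy-5-methyl-3-[(2R)-2-methylbutanoyl]-6-oxocyclohexa-1,3-dien-1-yl}methyl)-4-hydroxy-1,3-dimethyl-2,6-dioxocyclohex-4-en-1-yl (2R)-2-methylbutanoate | CC[C@@H](C)C(=O)O[C@]1(C)C(=O)C=C(O)[C@@](C)(CC2=C(OC)C(C(=O)[C@H](C)CC)=C(N)[C@@](C)(O)C2=O)C1=O
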